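# Proposed total synthesis of neocryptomerin by carbonylative alkyne annulation of a symmetric iodophenol

## The problem

Neocryptomerin **21** is a biflavone ether. Unit 1 is a 5-hydroxy-7-methoxyflavone whose ring B carries at C4' an oxygen that is bonded to C6 of unit 2, a 5,7,4'-trihydroxyflavone. There is no stereocenter, so the task is one of connectivity, regiochemistry and phenol differentiation only. The ether oxygen lies on ring A of unit 2 between the oxygenated carbons C5 and C7, so the diaryl ether must be made at a phenol with two ortho substituents. One phenolic oxygen (O7 of unit 1) is methylated and four are free, so the hydroxyls of unit 2 need a protecting group that can be removed beside an aryl methyl ether. The two 4-pyranone rings open under hot hydroxide, their C2–C3 double bonds can be over-reduced, and the tetraoxygenated ring A of unit 2 is easily oxidised once its phenols are free; unmasking therefore comes last and under mild conditions. The feature used is that in unit 2 the carbonyl carbon C4 lies between C4a and C3, while O1 sits on C8a next to C4a. An ortho-iodophenol, carbon monoxide and an arylacetylene supply exactly these atoms. Because C5 and C7 carry identical protected oxygens, the iodophenol derives from a phenol with a mirror plane through C6 and C8a, whose two ortho carbons are equivalent.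

## Retrosynthesis

**21 from 20.** The three O–benzyl bonds on O5, O7 and O4' of unit 2 are cut. Benzyl is chosen because hydrogenolysis leaves the methyl ether of unit 1 untouched; methyl or isopropyl ethers on unit 2 could not be told apart from it as safely. The hydroxyl at C5 of unit 1 stays free throughout, since it is hydrogen-bonded to the C4 carbonyl and unreactive. The forward step must cleave three benzyl ethers without reducing either pyranone.

**20 from 19.** The O1–C2 bond of unit 1 is cut, giving the 1,3-diketone **19**. Its ketone-bearing ring is a 2,6-dihydroxy-4-methoxyphenyl group, so either hydroxyl closes to the same 5-hydroxy-7-methoxyflavone and O5 needs no protecting group. A chalcone route to this ring would need a hydroxide-mediated aldol and an oxidant in the presence of unit 2. The forward step is an acid-catalysed cyclodehydration mild enough for aryl benzyl ethers.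

**19 from 16 and 17 (through 18).** The C2–C3 bond of unit 1 is cut between the two carbonyl groups. This separates the whole of unit 2, as benzoic acid **16**, from the commercial acetophenone **17**, and is the most convergent cut available. The forward reaction is C-acylation of the lithium polyanion of **17** by acid chloride **18**, so that no ester has to be made and rearranged first.

**16 from 15.** The ester C–O bond is cut. A tert-butyl ester is carried through the earlier steps because it resists a secondary amine at 90 °C, carbonate in methanol and peracid. It is removed by acid, so no hydroxide meets ring C of unit 2.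

**15 from 9, 11 and 12 (through 13 and 14).** Three bonds of unit 2 are cut: C4a–C4, C4–C3 and O1–C2. The neighbouring cuts, through a diketone or a chalcone, would require an acetyl group on the crowded, acid-sensitive ring A. Here that ring needs only an iodine, and ring C forms in one operation from iodophenol **9**, carbon monoxide **12** and alkyne **11**. The forward reaction must insert carbon monoxide before the alkyne is transferred and must close the six-membered ring, not the five-membered one.

**11 from 10.** The alkyne carbon–carbon bond is traced to the formyl group of aldehyde **10** by a one-carbon homologation.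

**9 from 8.** The C–I bond is cut. Phenol **8** has only two unsubstituted ring carbons on its oxygenated ring, both ortho to the hydroxyl and related by the mirror plane. Any mono-iodination therefore gives **9**, and O1 and C4 are fixed relative to the ether oxygen without discrimination among the ring-A oxygens.

**8 from 6 (through 7).** The C–O bond of the future O1 is traced to a formyl group by Baeyer–Villiger oxidation. The aldehyde serves three purposes: it acidifies the phenol used in the preceding coupling, it protects the trioxygenated ring from oxidation by divalent copper, and it is the latent hydroxyl. The forward step needs aryl migration in preference to hydride migration.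

**6 from 4 and 5.** The bond between the ether oxygen and ring B of unit 1 is cut. The phenoxide of **4** is hindered and deactivated by its para formyl group, and a para-fluorobenzoic ester is only weakly activated, so nucleophilic aromatic substitution is a poor match here and is held in reserve. A copper-mediated oxidative coupling with boronic acid **5** runs at room temperature and has precedent for acidic phenols with two ortho substituents. The reverse polarity, with ring A as electrophile, has no accessible halide.

**4 from 1 (through 2 and 3).** The O–benzyl bonds on the flanking oxygens and a temporary O–allyl bond on the central oxygen are cut. In **1** the central hydroxyl, para to the formyl group, is the most acidic, so it is alkylated first; it therefore receives a temporary allyl group (**2**). The flanking hydroxyls are then benzylated (**3**) and the allyl group is removed by zerovalent palladium to give **4**.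

## Roads not taken

**Alternative 1:** Ring B of unit 1 is built on the hindered oxygen instead of being attached to it. The C2'–C3' and C4'–C5' bonds of that ring are cut, leading to aryl ethynyl ether **A2** and methyl coumalate **A3**. In the forward sense the electron-rich alkyne of **A2** would add across C3 and C6 of the 2-pyranone **A3** in an inverse-demand (4+2) cycloaddition, and decarboxylative aromatisation would give methyl 4-aryloxybenzoate **A1**.
- Merits: the crowded aryl–oxygen bond is not made by a coupling that is sensitive to hindrance, and the para oxygen of ring A is present from the start, so no Baeyer–Villiger oxidation is needed. In these two respects this road is better than the chosen one.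
- Weak points: **A1** corresponds only to the stage of **8**, so both flavones remain to be built. **A2** requires a hydroquinone in which the hindered oxygen is already distinguished from the para oxygen, followed by strong-base acetylene formation. The cycloaddition must place the ester para and not meta. The methyl ester later has to be saponified beside, or before, a hydroxide-sensitive pyranone.
- Comparison: the chosen plan reaches **8** from **4** in two steps with commercial reagents, and its key step delivers a complete flavone, not a benzoate.

**Alternative 2:** Both pyranone rings are opened at O1–C2, which leads to the bis(1,3-diketone) **A5**. Acid would close both rings at once to **A4**, the tetrabenzyl ether of the target.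
- Merits: the chemistry is classical throughout, no pressure carbonylation is needed, and one operation forms two rings. In reliability of the ring closure itself this road is at least equal to the chosen one.
- Weak points: the difficulty moves into the assembly of **A5**. Unit 2 needs an acetyl group ortho to the free hydroxyl of the crowded aryloxy-dibenzyloxy ring, which means Friedel–Crafts or Fries chemistry under Lewis acid in the presence of benzyl ethers and an ester. Two separate acyl-transfer and rearrangement sequences must be run on one molecule that carries both a methyl ketone and a carboxyl function. O5 of unit 1 needs a fourth benzyl group. The route is several steps longer, and the key step settles none of the regiochemical questions.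
- Comparison: the chosen plan uses the diketone logic once, where it is cheap (commercial **17**), and replaces the second use by a one-step annulation of iodophenol **9**.

**Alternative 3:** Ring A of unit 2 is assembled by a Danheiser benzannulation. The bonds C8–C8a, C5–C6, C7–C8 and C4a–C5 are cut, leading to the diazo ketone **A7**, a 4-pyranone that already carries ring B, and to alkyne **A8**, whose two sp carbons bear the aryloxy and the silyloxy group. In the forward sense Wolff rearrangement, ketene–alkyne (2+2) cycloaddition, four-electron ring opening and six-electron electrocyclisation onto pyranone C3 would give **A6**, with the hydroxyl at C5 free and O7 silylated.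
- Merits: it forms the most bonds per step, it delivers ring A with every oxygen differentiated, and it needs neither a hindered ether coupling nor an iodination. On paper it is superior in these respects.
- Weak points: **A8** is a diether of an acetylenediol, a class of doubtful stability with little preparative background. The orientation of the (2+2) step depends on which oxygen polarises the alkyne more strongly, and the wrong sense would exchange the groups at C6 and C7. **A7** needs its own multistep preparation. Unit 1 must still be grown from the acetal of **A6**, with a labile silyl ether present.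
- Comparison: the chosen plan offers known reaction classes at every step and a regiochemical outcome fixed by symmetry instead of by polarisation.

Key step: step 8

Assumption: compounds 1, 5, 10, 12 and 17 and the reagents named in the steps are taken to be commercial; the phenol that becomes O1 of unit 2 is the one para to the ether oxygen.

## Route

Step 1
Reactants: 1 3,4,5-trihydroxybenzaldehyde
Product: 2 4-(allyloxy)-3,5-dihydroxybenzaldehyde
Conditions: allyl bromide (1.05 equiv), NaHCO3 (1.2 equiv), NaI (cat.), DMF, 40 °C
Reagents that add atoms: allyl bromide, C=CCBr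
Why: Regioselective Williamson mono-alkylation; the hydroxyl para to the formyl group is the most acidic, so hydrogencarbonate forms essentially only its phenoxide, as in the known 4-O-selective alkylation of polyhydroxybenzaldehydes.

Step 2
Reactants: 2 4-(allyloxy)-3,5-dihydroxybenzaldehyde
Product: 3 4-(allyloxy)-3,5-bis(benzyloxy)benzaldehyde
Conditions: BnBr (2.4 equiv), K2CO3 (3 equiv), DMF, 50 °C
Reagents that add atoms: benzyl bromide, BrCc1ccccc1
Why: Williamson etherification of the two remaining, equivalent phenols; the aldehyde and the allyl ether are inert to carbonate in DMF.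

Step 3
Reactants: 3 4-(allyloxy)-3,5-bis(benzyloxy)benzaldehyde
Product: 4 3,5-bis(benzyloxy)-4-hydroxybenzaldehyde
Conditions: Pd(PPh3)4 (2 mol %), morpholine (3 equiv), THF, rt
Reagents that add atoms: none
Why: Tsuji–Trost deallylation; zerovalent palladium ionises the allyl aryl ether to a pi-allyl complex and the stabilised phenoxide, and morpholine traps the allyl group, while benzyl ethers and the aldehyde are untouched.

Step 4
Reactants: 4 3,5-bis(benzyloxy)-4-hydroxybenzaldehyde; 5 [4-(tert-butoxycarbonyl)phenyl]boronic acid (2 equiv)
Product: 6 tert-butyl 4-[2,6-bis(benzyloxy)-4-formylphenoxy]benzoate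
Conditions: Cu(OAc)2 (2 equiv), pyridine (5 equiv), 4 Å molecular sieves, CH2Cl2, air, rt
Reagents that add atoms: none
Why: Chan–Lam oxidative O-arylation; the acidic phenol forms a copper phenoxide, the arylboronic acid transmetalates, and reductive elimination from a trivalent copper aryl phenoxide makes the C–O bond at room temperature. Acidic phenols with two ortho substituents are established substrates, and the formyl group keeps the trioxygenated ring from being oxidised by divalent copper.

Step 5
Reactants: 6 tert-butyl 4-[2,6-bis(benzyloxy)-4-formylphenoxy]benzoate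
Product: 8 tert-butyl 4-[2,6-bis(benzyloxy)-4-hydroxyphenoxy]benzoate, via aryl formate 7 (not isolated)
Conditions: mCPBA (1.5 equiv), CH2Cl2, 0 °C → rt; then K2CO3 (0.2 equiv), MeOH, rt
Reagents that add atoms: meta-chloroperoxybenzoic acid, O=C(OO)c1cccc(Cl)c1
Why: Baeyer–Villiger oxidation of an aryl aldehyde (Dakin-type); in the Criegee adduct the aryl group, which has an oxygen donor para to the migrating carbon, migrates in preference to hydride to give formate 7. Carbonate in methanol transesterifies the formate without touching the tert-butyl ester.

Step 6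
Reactants: 8 tert-butyl 4-[2,6-bis(benzyloxy)-4-hydroxyphenoxy]benzoate
Product: 9 tert-butyl 4-[2,6-bis(benzyloxy)-4-hydroxy-3-iodophenoxy]benzoate
Conditions: NIS (1.0 equiv), DMF, −20 → 0 °C, dark
Reagents that add atoms: N-iodosuccinimide, O=C1CCC(=O)N1I
Why: Electrophilic aromatic iodination ortho to a free phenol; the only unsubstituted carbons of the oxygenated ring are the two equivalent ones flanking the hydroxyl, the benzoate ring is deactivated, and one equivalent of reagent at low temperature limits di-iodination.

Step 7
Reactants: 10 4-(benzyloxy)benzaldehyde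
Product: 11 1-(benzyloxy)-4-ethynylbenzene
Conditions: dimethyl (1-diazo-2-oxopropyl)phosphonate (1.3 equiv), K2CO3 (2 equiv), MeOH/THF, rt
Reagents that add atoms: dimethyl (1-diazo-2-oxopropyl)phosphonate, CC(=O)C(=[N+]=[N-])P(=O)(OC)OC
Why: Seyferth–Gilbert homologation in the Ohira–Bestmann variant; methanolysis of the reagent gives the diazomethylphosphonate anion, which adds to the aldehyde, and cycloelimination with loss of nitrogen gives an alkylidene carbene that rearranges to the terminal alkyne.

Step 8
Reactants: 9 tert-butyl 4-[2,6-bis(benzyloxy)-4-hydroxy-3-iodophenoxy]benzoate; 12 carbon monoxide; 11 1-(benzyloxy)-4-ethynylbenzene (1.3 equiv)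
Product: 15 tert-butyl 4-({5,7-bis(benzyloxy)-2-[4-(benzyloxy)phenyl]-4-oxo-4H-chromen-6-yl}oxy)benzoate, via ortho-hydroxyaryl ynone 13 (not isolated), via diethylamino enone 14 (not isolated)
Conditions: PdCl2(PPh3)2 (5 mol %), CO (10 bar), Et2NH/DMF, 90 °C
Reagents that add atoms: none
Why: The divalent palladium precatalyst is reduced in the amine/alkyne medium to zerovalent palladium, which inserts into the C–I bond of 9; carbon monoxide then inserts to give an aroylpalladium iodide. The amine-deprotonated alkyne displaces iodide, and reductive elimination gives ynone 13, forming C4a–C4 and C4–C3. Diethylamine adds to 13 in conjugate fashion to give enaminone 14, and the ortho phenol attacks its beta carbon and expels the amine, forming O1–C2. Ring C is thus closed in a formally 6-endo-dig mode on the ynone, realised as a 6-endo-trig addition–elimination on the enaminone. The closest known reaction type is the palladium-catalysed carbonylative Sonogashira coupling of ortho-iodophenols with terminal alkynes in a secondary amine, which gives flavones directly. No stereocenter is formed. The step needs carbonyl insertion before alkynyl transfer (otherwise a 2-arylbenzofuran results), which is favoured by the electron-rich aryl palladium flanked by two ortho substituents, by carbon monoxide pressure and by the absence of copper. It also needs six- and not five-membered closure (otherwise an aurone results), which the secondary amine enforces through 14. The placement of O1 and C4 relative to the aryloxy group is fixed by the symmetry of 8, and only one hydroxyl is free to cyclise.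

Step 9
Reactants: 15 tert-butyl 4-({5,7-bis(benzyloxy)-2-[4-(benzyloxy)phenyl]-4-oxo-4H-chromen-6-yl}oxy)benzoate
Product: 16 4-({5,7-bis(benzyloxy)-2-[4-(benzyloxy)phenyl]-4-oxo-4H-chromen-6-yl}oxy)benzoic acid
Conditions: TFA/CH2Cl2 (1:4), 0 °C → rt
Reagents that add atoms: none
Why: Acidolysis of a tert-butyl ester by loss of 2-methylpropene; aryl benzyl ethers and the pyranone survive trifluoroacetic acid at room temperature for the short time needed, and no hydroxide meets ring C.

Step 10
Reactants: 16 4-({5,7-bis(benzyloxy)-2-[4-(benzyloxy)phenyl]-4-oxo-4H-chromen-6-yl}oxy)benzoic acid; 17 2',6'-dihydroxy-4'-methoxyacetophenone (1.2 equiv)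
Product: 19 1-(2,6-dihydroxy-4-methoxyphenyl)-3-[4-({5,7-bis(benzyloxy)-2-[4-(benzyloxy)phenyl]-4-oxo-4H-chromen-6-yl}oxy)phenyl]propane-1,3-dione, via acid chloride 18 (not isolated)
Conditions: (COCl)2 (1.1 equiv), DMF (cat.), CH2Cl2, 0 °C → rt, concentrate; then 17, LiN(SiMe3)2 (4 equiv), THF, −78 °C, add 18, −78 °C → rt
Reagents that add atoms: none
Why: Polyanion variant of the Baker–Venkataraman flavone synthesis; LiN(SiMe3)2 converts 17 into its bis(phenoxide) enolate, whose carbon is the most nucleophilic site and attacks 18, and one further equivalent deprotonates the diketone. Any O-acyl isomer is funnelled to the same product by base-mediated acyl migration, and flavone carboxylic acids are known to tolerate conversion to their chlorides.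

Step 11
Reactants: 19 1-(2,6-dihydroxy-4-methoxyphenyl)-3-[4-({5,7-bis(benzyloxy)-2-[4-(benzyloxy)phenyl]-4-oxo-4H-chromen-6-yl}oxy)phenyl]propane-1,3-dione
Product: 20 5,7-bis(benzyloxy)-2-[4-(benzyloxy)phenyl]-6-[4-(5-hydroxy-7-methoxy-4-oxo-4H-chromen-2-yl)phenoxy]-4H-chromen-4-one
Conditions: TsOH·H2O (0.2 equiv), toluene, 90 °C
Reagents that add atoms: none
Why: Acid-catalysed cyclodehydration of an ortho-hydroxyaryl 1,3-diketone; a phenol adds to the distal carbonyl (6-exo-trig) and the hemiketal loses water. The two hydroxyls of the ketone-bearing ring are equivalent, so only the 5-hydroxy-7-methoxyflavone can form.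

Step 12
Reactants: 20 5,7-bis(benzyloxy)-2-[4-(benzyloxy)phenyl]-6-[4-(5-hydroxy-7-methoxy-4-oxo-4H-chromen-2-yl)phenoxy]-4H-chromen-4-one
Product: 21 neocryptomerin
Conditions: H2 (1 atm), 10% Pd/C, THF/MeOH, rt
Reagents that add atoms: none
Why: Heterogeneous hydrogenolysis of three aryl benzyl ethers; the methyl ether, the diaryl ether and the conjugated pyranones are not cleaved at one atmosphere and room temperature, and the reaction is stopped once three equivalents of hydrogen are taken up.

## Compound list

1 | 3,4,5-trihydroxybenzaldehyde | O=Cc1cc(O)c(O)c(O)c1 | starting material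
2 | 4-(allyloxy)-3,5-dihydroxybenzaldehyde | C=CCOc1c(O)cc(C=O)cc1O | intermediate
3 | 4-(allyloxy)-3,5-bis(benzyloxy)benzaldehyde | C=CCOc1c(OCc2ccccc2)cc(C=O)cc1OCc1ccccc1 | intermediate
4 | 3,5-bis(benzyloxy)-4-hydroxybenzaldehyde | O=Cc1cc(OCc2ccccc2)c(O)c(OCc2ccccc2)c1 | intermediate
5 | [4-(tert-butoxycarbonyl)phenyl]boronic acid | CC(C)(C)OC(=O)c1ccc(B(O)O)cc1 | starting material
6 | tert-butyl 4-[2,6-bis(benzyloxy)-4-formylphenoxy]benzoate | CC(C)(C)OC(=O)c1ccc(Oc2c(OCc3ccccc3)cc(C=O)cc2OCc2ccccc2)cc1 | intermediate
7 | tert-butyl 4-[2,6-bis(benzyloxy)-4-(formyloxy)phenoxy]benzoate | CC(C)(C)OC(=O)c1ccc(Oc2c(OCc3ccccc3)cc(OC=O)cc2OCc2ccccc2)cc1 | intermediate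
8 | tert-butyl 4-[2,6-bis(benzyloxy)-4-hydroxyphenoxy]benzoate | CC(C)(C)OC(=O)c1ccc(Oc2c(OCc3ccccc3)cc(O)cc2OCc2ccccc2)cc1 | intermediate
9 | tert-butyl 4-[2,6-bis(benzyloxy)-4-hydroxy-3-iodophenoxy]benzoate | CC(C)(C)OC(=O)c1ccc(Oc2c(OCc3ccccc3)cc(O)c(I)c2OCc2ccccc2)cc1 | intermediate
10 | 4-(benzyloxy)benzaldehyde | O=Cc1ccc(OCc2ccccc2)cc1 | starting material
11 | 1-(benzyloxy)-4-ethynylbenzene | C#Cc1ccc(OCc2ccccc2)cc1 | intermediate
12 | carbon monoxide | [C-]#[O+] | starting material
13 | tert-butyl 4-[2,6-bis(benzyloxy)-3-{3-[4-(benzyloxy)phenyl]prop-2-ynoyl}-4-hydroxyphenoxy]benzoate | CC(C)(C)OC(=O)c1ccc(Oc2c(OCc3ccccc3)cc(O)c(C(=O)C#Cc3ccc(OCc4ccccc4)cc3)c2OCc2ccccc2)cc1 | intermediate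
14 | tert-butyl 4-[2,6-bis(benzyloxy)-3-{(2E)-3-[4-(benzyloxy)phenyl]-3-(diethylamino)prop-2-enoyl}-4-hydroxyphenoxy]benzoate | CC(C)(C)OC(=O)c1ccc(Oc2c(OCc3ccccc3)cc(O)c(C(=O)/C=C(/N(CC)CC)c3ccc(OCc4ccccc4)cc3)c2OCc2ccccc2)cc1 | intermediate
15 | tert-butyl 4-({5,7-bis(benzyloxy)-2-[4-(benzyloxy)phenyl]-4-oxo-4H-chromen-6-yl}oxy)benzoate | CC(C)(C)OC(=O)c1ccc(Oc2c(OCc3ccccc3)cc3oc(-c4ccc(OCc5ccccc5)cc4)cc(=O)c3c2OCc2ccccc2)cc1 | intermediate
16 | 4-({5,7-bis(benzyloxy)-2-[4-(benzyloxy)phenyl]-4-oxo-4H-chromen-6-yl}oxy)benzoic acid | O=C(O)c1ccc(Oc2c(OCc3ccccc3)cc3oc(-c4ccc(OCc5ccccc5)cc4)cc(=O)c3c2OCc2ccccc2)cc1 | intermediate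
17 | 2',6'-dihydroxy-4'-methoxyacetophenone | CC(=O)c1c(O)cc(OC)cc1O | starting material
18 | 4-({5,7-bis(benzyloxy)-2-[4-(benzyloxy)phenyl]-4-oxo-4H-chromen-6-yl}oxy)benzoyl chloride | O=C(Cl)c1ccc(Oc2c(OCc3ccccc3)cc3oc(-c4ccc(OCc5ccccc5)cc4)cc(=O)c3c2OCc2ccccc2)cc1 | intermediate
19 | 1-(2,6-dihydroxy-4-methoxyphenyl)-3-[4-({5,7-bis(benzyloxy)-2-[4-(benzyloxy)phenyl]-4-oxo-4H-chromen-6-yl}oxy)phenyl]propane-1,3-dione | COc1cc(O)c(C(=O)CC(=O)c2ccc(Oc3c(OCc4ccccc4)cc4oc(-c5ccc(OCc6ccccc6)cc5)cc(=O)c4c3OCc3ccccc3)cc2)c(O)c1 | intermediate
20 | 5,7-bis(benzyloxy)-2-[4-(benzyloxy)phenyl]-6-[4-(5-hydroxy-7-methoxy-4-oxo-4H-chromen-2-yl)phenoxy]-4H-chromen-4-one | COc1cc(O)c2c(=O)cc(-c3ccc(Oc4c(OCc5ccccc5)cc5oc(-c6ccc(OCc7ccccc7)cc6)cc(=O)c5c4OCc4ccccc4)cc3)oc2c1 | intermediate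
21 | neocryptomerin, 5,7-dihydroxy-6-[4-(5-hydroxy-7-methoxy-4-oxo-4H-chromen-2-yl)phenoxy]-2-(4-hydroxyphenyl)-4H-chromen-4-one | COc1cc(O)c2c(=O)cc(-c3ccc(Oc4c(O)cc5oc(-c6ccc(O)cc6)cc(=O)c5c4O)cc3)oc2c1 | target

## Step count and least certain steps

Total: 12 steps. Longest linear sequence: 11 steps (steps 1 to 6 and 8 to 12, from 1 to 21); step 7 is a one-step side branch.

**Step 8 (key step).** Three things may go wrong. The alkynyl group may be transferred before carbon monoxide inserts, so that direct Sonogashira coupling and five-membered closure take over. The aroylpalladium may be intercepted by diethylamine (aminocarbonylation). Oxidative addition at the electron-rich C–I bond with two ortho substituents may be slow. Fallback, which builds ring C by aldol and oxidation and not by carbonylation: from 9, Stille coupling with tributyl(1-ethoxyvinyl)stannane [PdCl2(PPh3)2, dioxane, 90 °C] gives tert-butyl 4-[2,6-bis(benzyloxy)-3-(1-ethoxyethenyl)-4-hydroxyphenoxy]benzoate F1. Aqueous HCl in THF hydrolyses it to tert-butyl 4-[3-acetyl-2,6-bis(benzyloxy)-4-hydroxyphenoxy]benzoate F2. Claisen–Schmidt condensation of F2 with aldehyde 10 (KOH, EtOH/THF, rt) gives the 2'-hydroxychalcone tert-butyl 4-[2,6-bis(benzyloxy)-3-{(2E)-3-[4-(benzyloxy)phenyl]prop-2-enoyl}-4-hydroxyphenoxy]benzoate F3. Iodine-catalysed oxidative cyclisation in DMSO at 120 °C returns to the route at 15.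

**Step 4.** Transmetalation of the electron-poor arylboronic acid may be slow and protodeboronation may compete, so that conversion of the hindered phenol stalls. Fallback: from 4, nucleophilic aromatic substitution on tert-butyl 4-fluorobenzoate (Cs2CO3, DMSO, 130 °C) leads directly to 6. This is the reserve and not the first choice because the phenoxide is deactivated and the fluoride only weakly activated.

**Step 5.** Hydride may migrate instead of aryl in the Criegee adduct, which oxidises the aldehyde to the carboxylic acid; the aryloxy donor is twisted out of conjugation by its two ortho neighbours and weakened by its ester. Fallback, which oxidises before the ether is made: from 4, a true Dakin oxidation of the para-hydroxybenzaldehyde (H2O2, NaOH, aqueous THF) gives 2,6-bis(benzyloxy)benzene-1,4-diol F4. Its unhindered and more acidic hydroxyl is mono-allylated (allyl bromide 1 equiv, K2CO3, acetone) to 4-(allyloxy)-2,6-bis(benzyloxy)phenol F5. The now electron-rich hindered phenoxide is arylated with tert-butyl 4-fluorobenzoate (Cs2CO3, DMSO, 120 °C) to tert-butyl 4-[4-(allyloxy)-2,6-bis(benzyloxy)phenoxy]benzoate F6. Deallylation with Pd(PPh3)4 and morpholine returns to the route at 8. This fallback replaces steps 4 and 5 together.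

**Step 10.** The polyanion may be acylated on oxygen or twice, or the excess amide base may attack the pyranone of unit 2. Fallback, the classical two-stage sequence: from 16 and 17, Steglich esterification (EDC·HCl, DMAP, CH2Cl2) gives the mono-ester 2-acetyl-3-hydroxy-5-methoxyphenyl 4-({5,7-bis(benzyloxy)-2-[4-(benzyloxy)phenyl]-4-oxo-4H-chromen-6-yl}oxy)benzoate F7. Baker–Venkataraman rearrangement (KOtBu, THF, 0 °C → rt) returns to the route at 19.

**Step 12.** The C2–C3 double bonds may be over-reduced, or the reaction may stall when partly debenzylated material precipitates on the catalyst. Fallback, a Lewis-acid cleavage in place of hydrogenolysis: from 20, BCl3 with pentamethylbenzene in CH2Cl2 at −78 °C removes the three benzyl groups and leads directly to 21. The methyl ether, which is not peri to a carbonyl group, is retained.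

## Further compounds

F1 | step 8 | tert-butyl 4-[2,6-bis(benzyloxy)-3-(1-ethoxyethenyl)-4-hydroxyphenoxy]benzoate | C=C(OCC)c1c(O)cc(OCc2ccccc2)c(Oc2ccc(C(=O)OC(C)(C)C)cc2)c1OCc1ccccc1
F2 | step 8 | tert-butyl 4-[3-acetyl-2,6-bis(benzyloxy)-4-hydroxyphenoxy]benzoate | CC(=O)c1c(O)cc(OCc2ccccc2)c(Oc2ccc(C(=O)OC(C)(C)C)cc2)c1OCc1ccccc1
F3 | step 8 | tert-butyl 4-[2,6-bis(benzyloxy)-3-{(2E)-3-[4-(benzyloxy)phenyl]prop-2-enoyl}-4-hydroxyphenoxy]benzoate | O=C(/C=C/c1ccc(OCc2ccccc2)cc1)c1c(O)cc(OCc2ccccc2)c(Oc2ccc(C(=O)OC(C)(C)C)cc2)c1OCc1ccccc1
F0 | step 4 | none | none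
F4 | step 5 | 2,6-bis(benzyloxy)benzene-1,4-diol | Oc1cc(OCc2ccccc2)c(O)c(OCc2ccccc2)c1
F5 | step 5 | 4-(allyloxy)-2,6-bis(benzyloxy)phenol | C=CCOc1cc(OCc2ccccc2)c(O)c(OCc2ccccc2)c1
F6 | step 5 | tert-butyl 4-[4-(allyloxy)-2,6-bis(benzyloxy)phenoxy]benzoate | C=CCOc1cc(OCc2ccccc2)c(Oc2ccc(C(=O)OC(C)(C)C)cc2)c(OCc2ccccc2)c1
F7 | step 10 | 2-acetyl-3-hydroxy-5-methoxyphenyl 4-({5,7-bis(benzyloxy)-2-[4-(benzyloxy)phenyl]-4-oxo-4H-chromen-6-yl}oxy)benzoate | CC(=O)c1c(O)cc(OC)cc1OC(=O)c1ccc(Oc2c(OCc3ccccc3)cc3oc(-c4ccc(OCc5ccccc5)cc4)cc(=O)c3c2OCc2ccccc2)cc1
F0 | step 12 | none | none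
A1 | alternative 1 | methyl 4-[2,6-bis(benzyloxy)-4-(methoxymethoxy)phenoxy]benzoate | COC(=O)c1ccc(Oc2c(OCc3ccccc3)cc(OCOC)cc2OCc2ccccc2)cc1
A2 | alternative 1 | 1,3-bis(benzyloxy)-2-(ethynyloxy)-5-(methoxymethoxy)benzene | C#COc1c(OCc2ccccc2)cc(OCOC)cc1OCc1ccccc1
A3 | alternative 1 | methyl coumalate (methyl 2-oxo-2H-pyran-5-carboxylate) | COC(=O)c1ccc(=O)oc1
A4 | alternative 2 | 5,5'',7'',4'''-tetra-O-benzylneocryptomerin | COc1cc(OCc2ccccc2)c2c(=O)cc(-c3ccc(Oc4c(OCc5ccccc5)cc5oc(-c6ccc(OCc7ccccc7)cc6)cc(=O)c5c4OCc4ccccc4)cc3)oc2c1
A5 | alternative 2 | 1-[2-(benzyloxy)-6-hydroxy-4-methoxyphenyl]-3-{4-[2,6-bis(benzyloxy)-3-{3-[4-(benzyloxy)phenyl]-3-oxopropanoyl}-4-hydroxyphenoxy]phenyl}propane-1,3-dione | COc1cc(O)c(C(=O)CC(=O)c2ccc(Oc3c(OCc4ccccc4)cc(O)c(C(=O)CC(=O)c4ccc(OCc5ccccc5)cc4)c3OCc3ccccc3)cc2)c(OCc2ccccc2)c1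
A6 | alternative 3 | 4'-O-benzyl-7-O-triisopropylsilyl-6-O-[4-(1,3-dioxolan-2-yl)phenyl]scutellarein | O=c1cc(-c2ccc(OCc3ccccc3)cc2)oc2cc(O[Si](C(C)C)(C(C)C)C(C)C)c(Oc3ccc(C4OCCO4)cc3)c(O)c12
A7 | alternative 3 | 6-[4-(benzyloxy)phenyl]-2-(diazoacetyl)-4H-pyran-4-one | [N-]=[N+]=CC(=O)c1cc(=O)cc(-c2ccc(OCc3ccccc3)cc2)o1
A8 | alternative 3 | 2-{4-[({[tri(propan-2-yl)silyl]oxy}ethynyl)oxy]phenyl}-1,3-dioxolane | CC(C)[Si](OC#COc1ccc(C2OCCO2)cc1)(C(C)C)C(C)C
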